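**Assumption:** the target SMILES contains no stereocentre (each quaternary carbon carries two methyl groups). The compound is achiral, so there is no enantiomer to select and no step has to set configuration.

## Retrosynthetic overview
1. Target ⇒ bis(2H-chromene) analogue. The last step only saturates the two C3=C4 bonds and does not change the skeleton.
2. Bis(2H-chromene) ⇒ bis(aryl 1,1-dimethylpropargyl ether). Both pyran rings close together by 6-endo attack of each ortho carbon on the alkyne, and the O–CMe2 bonds stay intact.
3. Bis(ether) ⇒ phloretin + two 3-chloro-3-methylbut-1-yne. This is the key disconnection, at the two aryl O–CMe2 bonds. Attaching oxygen first delivers exactly one five-carbon unit per ring and fixes the ring A regiochemistry (ether on 4'-O, with C3' and C5' equivalent).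
4. Ring order: both benzene rings and the three-carbon ketone bridge are bought with phloretin. The two oxygen rings form together in step 2 and are brought to the chroman level in step 3.

## Route

Step 1
Reactants: 1 phloretin [3-(4-hydroxyphenyl)-1-(2,4,6-trihydroxyphenyl)propan-1-one]; 2 3-chloro-3-methylbut-1-yne
Product: 3 1-[2,6-dihydroxy-4-(2-methylbut-3-yn-2-yloxy)phenyl]-3-[4-(2-methylbut-3-yn-2-yloxy)phenyl]propan-1-one
Conditions: Cs2CO3 (3.2 equiv), Cu(MeCN)4PF6 (5 mol%), Ph-pybox [2,6-bis(4-phenyl-4,5-dihydrooxazol-2-yl)pyridine, either enantiomer, 6 mol%], DMF, argon, 0 °C; 2 (2.15 equiv) added over 2 h, then rt, 6 h; pH 5 phosphate buffer work-up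
Reagents that add atoms: 3-chloro-3-methylbut-1-yne (2), C#CC(C)(C)Cl
Why: Proposed new method: a twofold, site-selective copper-allenylidene O-alkylation of an unprotected tetraphenol, which has not been shown; the closest known reaction type is the copper-catalysed propargylic substitution that converts single monophenols into aryl 1,1-dimethylpropargyl ethers (CuCl2, DBU). Monovalent copper forms the acetylide of 2, chloride leaves to give the cationic allenylidene Cu=C=C=CMe2, a phenoxide adds to its tertiary gamma carbon, and protonolysis frees the ether. Slightly more than three equivalents of base keep the ring B phenoxide (pKa about 10) ionised beside the more acidic ring A, so the two fast nucleophiles are the unhindered 4-O and 4'-O anions. The 2'/6'-oxygens are flanked by the acyl group, engaged with the ketone, and kept away from the tertiary carbon by the phenyl walls of the pybox ligand, which also stops the acylphloroglucinolate from sequestering copper. The hard, cation-like electrophile and the caesium counter-ion in DMF favour O- over C-attack on ring A, slow addition of 2 limits a third alkylation, and no stereocentre is formed.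

Step 2
Reactants: 3 1-[2,6-dihydroxy-4-(2-methylbut-3-yn-2-yloxy)phenyl]-3-[4-(2-methylbut-3-yn-2-yloxy)phenyl]propan-1-one
Product: 4 1-(5,7-dihydroxy-2,2-dimethyl-2H-chromen-6-yl)-3-(2,2-dimethyl-2H-chromen-6-yl)propan-1-one
Conditions: Ph3PAuNTf2 (4 mol%), dry CH2Cl2, rt, 2 h
Reagents that add atoms: none
Why: In this gold-catalysed intramolecular alkyne hydroarylation (6-endo-dig, Friedel–Crafts type), the cationic monovalent gold π-acid activates each terminal alkyne, the ortho carbon attacks (C3 of ring B; C3', equivalent to C5', of the very electron-rich ring A), and protodeauration gives the 2H-chromene at room temperature without breaking the O–CMe2 bonds, so the oxygen pattern fixed in step 1 carries over unchanged and no stereocentre is formed.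

Step 3
Reactants: 4 1-(5,7-dihydroxy-2,2-dimethyl-2H-chromen-6-yl)-3-(2,2-dimethyl-2H-chromen-6-yl)propan-1-one
Product: 5 1-(5,7-dihydroxy-2,2-dimethylchroman-6-yl)-3-(2,2-dimethylchroman-6-yl)propan-1-one (CNP0080574.0)
Conditions: H2 (1 atm), 10% Pd/C (5 mol% Pd), EtOAc, rt, 3 h, stopped after uptake of 2 equiv H2
Reagents that add atoms: none
Why: In this heterogeneous catalytic hydrogenation the two cis-disubstituted, styrene-type C3=C4 bonds are saturated quickly at 1 atm, while the hydrogen-bonded aryl ketone flanked by two ortho hydroxyls behaves as a vinylogous acid and is not reduced under these mild conditions, and no stereocentre is formed.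

## Compound list
1 | phloretin, 3-(4-hydroxyphenyl)-1-(2,4,6-trihydroxyphenyl)propan-1-one (achiral) | O=C(CCc1ccc(O)cc1)c1c(O)cc(O)cc1O | starting material
2 | 3-chloro-3-methylbut-1-yne (achiral) | C#CC(C)(C)Cl | starting material
3 | 1-[2,6-dihydroxy-4-(2-methylbut-3-yn-2-yloxy)phenyl]-3-[4-(2-methylbut-3-yn-2-yloxy)phenyl]propan-1-one (achiral) | C#CC(C)(C)Oc1ccc(CCC(=O)c2c(O)cc(OC(C)(C)C#C)cc2O)cc1 | intermediate
4 | 1-(5,7-dihydroxy-2,2-dimethyl-2H-chromen-6-yl)-3-(2,2-dimethyl-2H-chromen-6-yl)propan-1-one (achiral) | CC1(C)C=Cc2cc(CCC(=O)c3c(O)cc4c(c3O)C=CC(C)(C)O4)ccc2O1 | intermediate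
5 | 1-(5,7-dihydroxy-2,2-dimethylchroman-6-yl)-3-(2,2-dimethylchroman-6-yl)propan-1-one (achiral) | CC1(C)CCc2cc(CCC(=O)c3c(O)cc4c(c3O)CCC(C)(C)O4)ccc2O1 | target

## Step count and risks
Total step count: 3. Longest linear sequence: 3.

**Risk 1, step 1 (the proposed new step).**
- Possible failures are a third alkylation at 2'-O, C-alkylation of ring A at C3', or loss of 2 by elimination.
- The fallback uses known chemistry and replaces catalyst control by internal protection. It sets out from 2 and uses bought rac-naringenin F1. In F1 one ortho oxygen of ring A is tied up in the flavanone heterocycle and the other is the inert chelated 5-OH, so only the two wanted hydroxyls are free.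
- Standard aryl propargyl ether formation (2, K2CO3, KI, CuI, acetone, 55 °C) gives the 7,4'-bis(1,1-dimethylpropargyl) ether of naringenin F2.
- Ph3PAuNTf2 in CH2Cl2 closes both chromenes. It gives the angular 7,8-fused pyranoflavanone F3 together with the linear 6,7-fused pyranoflavanone F4.
- The mixture is not separated. Alkaline catalytic hydrogenation (H2, Pd/C, aqueous KOH/EtOH, then acidification) is the known flavanone-to-dihydrochalcone reduction. It opens the heterocycle by retro-oxa-Michael reaction and saturates the chalcone and both chromene double bonds.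
- Ring opening makes the two ortho oxygens equivalent, so both isomers converge and the racemic centre is erased. The fallback comes back to the route at 5.

**Risk 2, step 2.**
- The tertiary propargylic ethers may ionise on the π-acid, or the polyphenol may slow the gold catalyst.
- The fallback gives up alkyne activation for a pericyclic cascade in which the flanking hydroxyls are blocked. It sets out from 3.
- Ac2O, pyridine and DMAP give the 2',6'-diacetate of the bis(propargyl ether) F5.
- Heating F5 in 1,2-dichlorobenzene at 180 °C triggers the aromatic propargyl Claisen rearrangement, 1,5-hydrogen shift and oxa-6π electrocyclisation on both rings. Only the phenol oxygen released by the [3,3] shift can close, which gives the bis(chromene) diacetate F6 with the same regiochemistry.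
- K2CO3 in MeOH removes the acetates, and the fallback comes back to the route at 4.

**Risk 3, step 3.**
- Pd/C may over-reduce the aryl ketone or cleave the allylic O–C2 bonds of the chromenes.
- The fallback moves the reduction ahead of ring closure. It sets out from 3.
- Semi-hydrogenation over Pd/CaCO3 poisoned with Pb(OAc)2, with quinoline, gives the bis(1,1-dimethylallyl) ether F7.
- Heating F7 in N,N-diethylaniline at 130 °C brings about a twofold aromatic Claisen rearrangement to 3,3'-diprenylphloretin F8.
- Acid-catalysed intramolecular hydroalkoxylation (p-TsOH, toluene, 60 °C) closes both chroman rings directly, and the fallback comes back to the route at 5.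
- Ring A can also close through 2'-OH, so the 8-acyl regioisomer F9 has to be removed by chromatography.

## Further compounds
F1 | step 1 | rac-naringenin, 5,7-dihydroxy-2-(4-hydroxyphenyl)chroman-4-one (bought) | O=C1CC(c2ccc(O)cc2)Oc2cc(O)cc(O)c12
F2 | step 1 | rac-5-hydroxy-7-(2-methylbut-3-yn-2-yloxy)-2-[4-(2-methylbut-3-yn-2-yloxy)phenyl]chroman-4-one | O=C1CC(c2ccc(OC(C)(C)C#C)cc2)Oc2cc(OC(C)(C)C#C)cc(O)c12
F3 | step 1 | rac angular 7,8-fused pyranoflavanone, 5-hydroxy-8,8-dimethyl-2-(2,2-dimethyl-2H-chromen-6-yl)-2,3-dihydro-4H,8H-pyrano[2,3-f]chromen-4-one | O=C1CC(c3ccc4c(c3)C=CC(C)(C)O4)Oc2c1c(O)cc1OC(C)(C)C=Cc12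
F4 | step 1 | rac linear 6,7-fused pyranoflavanone, 5-hydroxy-2,2-dimethyl-8-(2,2-dimethyl-2H-chromen-6-yl)-7,8-dihydro-2H,6H-pyrano[3,2-g]chromen-6-one | O=C1CC(c4ccc5c(c4)C=CC(C)(C)O5)Oc2cc3OC(C)(C)C=Cc3c(O)c12
F5 | step 2 | 5-(2-methylbut-3-yn-2-yloxy)-2-{3-[4-(2-methylbut-3-yn-2-yloxy)phenyl]propanoyl}benzene-1,3-diyl diacetate | C#CC(C)(C)Oc1ccc(CCC(=O)c2c(OC(C)=O)cc(OC(C)(C)C#C)cc2OC(C)=O)cc1
F6 | step 2 | 6-[3-(2,2-dimethyl-2H-chromen-6-yl)propanoyl]-2,2-dimethyl-2H-chromene-5,7-diyl diacetate | CC1(C)C=Cc2cc(CCC(=O)c3c(OC(C)=O)cc4c(c3OC(C)=O)C=CC(C)(C)O4)ccc2O1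
F7 | step 3 | 1-[2,6-dihydroxy-4-(2-methylbut-3-en-2-yloxy)phenyl]-3-[4-(2-methylbut-3-en-2-yloxy)phenyl]propan-1-one | C=CC(C)(C)Oc1ccc(CCC(=O)c2c(O)cc(OC(C)(C)C=C)cc2O)cc1
F8 | step 3 | 3,3'-diprenylphloretin, 3-[4-hydroxy-3-(3-methylbut-2-enyl)phenyl]-1-[2,4,6-trihydroxy-3-(3-methylbut-2-enyl)phenyl]propan-1-one | CC(C)=CCc1cc(CCC(=O)c2c(O)cc(O)c(CC=C(C)C)c2O)ccc1O
F9 | step 3 | 1-(5,7-dihydroxy-2,2-dimethylchroman-8-yl)-3-(2,2-dimethylchroman-6-yl)propan-1-one (regioisomeric by-product) | CC1(C)CCc2cc(CCC(=O)c3c(O)cc(O)c4c3OC(C)(C)CC4)ccc2O1
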